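**Plan**

1. Retrosynthesis (eunicellane numbering: C1/C10 ring fusion, C11=C12, C14 i‑Pr, C3 CO2Me, C4 hemiketal, C7 Me, C8 O‑acyl): cut the C8–O acyl bond; then O7–C4 and C7–CH3, back through a bridged pyranone to a furan spanning C4–C7; then C7–C8 (ring closure of the ten‑membered carbocycle) and C2–C3 (enolate alkylation); last the two cyclohexene bonds C10–C11 and C1–C14 in one [4+2].
2. Forward: the cyclohexene (C1, C10–C14) is made first, cis‑fused to a δ‑lactone. The lactone is opened to a C2 iodide arm and a C8 aldehyde arm. A 2,5‑disubstituted furan is attached at C3 and closes the ten‑membered ring at C8. The furan is then unravelled to the O‑bridged dihydrofuran hemiketal, and the urocanate comes last.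
3. Enabling feature: the C1–C10 bond is shared by the six‑ and ten‑membered rings, its flanking methylenes C2 and C9 are cis, and C8 bears oxygen. The chain C2–C1–C10–C9–C8–O is therefore a latent 5,6‑dihydropyran‑2‑one, whose ring‑locked Z C1=C10 is the dienophile. A diene oxygen at C12 (a helper) later directs i‑Pr to C14 and then becomes the C11=C12 alkene.
4. Stereochemistry: C1/C10 come from the catalyst‑controlled suprafacial cycloaddition; C14 is relayed from them (cuprate anti to the lactone); C8 is set by Ru–TsDPEN reduction; C7 by attack anti to the carbon bridge of the bicyclic pyranone; C4 by the bridge; C3 by equilibration.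

Key step: step 2

Assumption: C3 is the α‑carbon of a masked β‑keto ester and equilibrates through the ring‑opened 4‑keto form; the (3R) epimer of the target is taken to be the thermodynamic one, and 15–24 are carried as C3 epimer mixtures.
Assumption: 3, 13 and 26 are purchased.

**Step 1**
Reactants: 1 pent‑1‑en‑3‑one
Product: 2 (Z)‑3‑(tert‑butyldimethylsilyloxy)penta‑1,3‑diene
Conditions: TBSOTf, Et3N, Et2O, 0 °C
Reagents that add atoms: tert‑butyldimethylsilyl trifluoromethanesulfonate CC(C)(C)[Si](C)(C)OS(=O)(=O)C(F)(F)F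
Why: Soft enolisation of the ethyl ketone at its CH2 (silyl enol ether formation) should give the cross‑conjugated 2‑silyloxy diene as the Z enol ether, with CH3 trans to the vinyl group so that the s‑cis diene is accessible.

**Step 2**
Reactants: 2 (Z)‑3‑(tert‑butyldimethylsilyloxy)penta‑1,3‑diene; 3 5,6‑dihydro‑2H‑pyran‑2‑one
Product: 4 cis‑fused cycloadduct (δ‑lactone fused at C1/C10 to a cyclohexene with C12–OTBS enol ether and C11–CH3)
Conditions: AlBr3‑activated (R)‑B‑(o‑tolyl)‑diphenylprolinol oxazaborolidine (10 mol%), 2 (1.5 equiv), CH2Cl2, −40 °C; Et3N quench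
Reagents that add atoms: none
Why: The cationic oxazaborolidine binds the lactone carbonyl and lowers its LUMO, and the 2‑silyloxy diene adds in a concerted, asynchronous, normal‑demand [4+2] cycloaddition in which C10–C11 forms ahead of C1–C14. The closest known reaction type is the cationic‑oxazaborolidine‑catalysed Diels–Alder addition of 2‑silyloxy‑1,3‑dienes to cyclic enones and α,β‑unsaturated esters. The cyclohexene ring is closed by intermolecular suprafacial [4+2] cycloaddition and is annulated cis onto the lactone. C1 and C10 are cis because the lactone ring fixes the dienophile as Z and both bonds form on one face; their absolute configuration comes from the catalyst, whose aryl group shields one face of the bound lactone (the antipodal catalyst is equally available); C11 follows from the Z enol ether and the endo transition state and is removed later. The step needs regioselectivity (the silyloxy group on C12 makes C11 the nucleophilic terminus, which pairs with the β‑carbon C10), cis fusion (secured by the cyclic dienophile) and enantiofacial selectivity (secured by the catalyst).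

**Step 3**
Reactants: 4 cis‑fused cycloadduct
Product: 5 cis‑fused enone lactone (C12 ketone with C13=C14)
Conditions: Pd(OAc)2 (1.1 equiv), MeCN, rt
Reagents that add atoms: none
Why: Ito–Saegusa oxidation of the regiodefined silyl enol ether gives a C13 palladium enolate whose only β‑hydrogens are on C14, so the enone should form at C13=C14.

**Step 4**
Reactants: 5 cis‑fused enone lactone
Product: 7 cis‑fused keto lactone (i‑Pr at C14 trans to the C1 arm), via TMS enol ether 6 (not isolated)
Conditions: i‑PrMgCl, CuBr·SMe2 (20 mol%), TMSCl, THF, −78 °C; then 1 M HCl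
Reagents that add atoms: isopropylmagnesium chloride CC(C)[Mg]Cl; chlorotrimethylsilane C[Si](C)(C)Cl (in 6 only)
Why: Copper‑catalysed conjugate addition should deliver isopropyl to C14 on the convex face, anti to the cis lactone arms on C1 and C10 (as in 4‑substituted cyclohexenones), which sets C14 trans to the C1 substituent.

**Step 5**
Reactants: 7 cis‑fused keto lactone
Product: 8 enol triflate (C11=C12, OTf on C12)
Conditions: Tf2O, 2,6‑di‑tert‑butyl‑4‑methylpyridine, CH2Cl2, 0 °C → rt
Reagents that add atoms: trifluoromethanesulfonic anhydride O=S(=O)(OS(=O)(=O)C(F)(F)F)C(F)(F)F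
Why: Enol triflate formation with a hindered pyridine base favours the more substituted enol triflate, which places the double bond at C11=C12 and erases the inconsequential C11 stereocentre.

**Step 6**
Reactants: 8 enol triflate
Product: 9 cis‑fused lactone with the C11=C12 alkene (8‑isopropyl‑5‑methyl‑3,4,4a,7,8,8a‑hexahydro‑1H‑isochromen‑1‑one)
Conditions: Pd(OAc)2 (5 mol%), PPh3, HCO2H, n‑Bu3N, DMF, 60 °C
Reagents that add atoms: none
Why: Palladium‑catalysed formate reduction of an enol triflate replaces OTf by H without moving the double bond, and the lactone is inert.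

**Step 7**
Reactants: 9 cis‑fused lactone
Product: 10 diol (C2–OH and C8–OH)
Conditions: LiAlH4, THF, 0 °C; Fieser work‑up
Reagents that add atoms: none
Why: Hydride reduction of the lactone gives the 1,5‑diol and leaves the trisubstituted alkene untouched.

**Step 8**
Reactants: 10 diol
Product: 11 mono‑TES ether (C8–OTES, free C2–OH)
Conditions: TESCl (1.05 equiv), imidazole, CH2Cl2, −78 → −40 °C
Reagents that add atoms: chlorotriethylsilane CC[Si](CC)(CC)Cl
Why: Kinetic silylation should favour the unhindered CH2CH2OH (C8) over the CH2OH (C2), which is flanked by the ring and the C14 isopropyl group.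

**Step 9**
Reactants: 11 mono‑TES ether
Product: 12 primary iodide (C2–I)
Conditions: I2, PPh3, imidazole, CH2Cl2, 0 °C
Reagents that add atoms: iodine II
Why: Appel‑type iodination converts the remaining primary alcohol to the iodide, with imidazole buffering the silyl ether.

**Step 10**
Reactants: 13 methyl 2‑(furan‑2‑yl)acetate
Product: 14 methyl 2‑(5‑bromofuran‑2‑yl)acetate
Conditions: NBS, DMF, 0 °C, dark
Reagents that add atoms: N‑bromosuccinimide O=C1CCC(=O)N1Br
Why: Electrophilic bromination of a 2‑alkylfuran occurs at the free α‑position.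

**Step 11**
Reactants: 12 primary iodide; 14 methyl 2‑(5‑bromofuran‑2‑yl)acetate
Product: 15 alkylated furyl ester (C2–C3 bond; C3 epimers)
Conditions: 14 (1.5 equiv), LDA, THF, −78 °C; then 12, HMPA, −78 → 0 °C
Reagents that add atoms: none
Why: SN2 alkylation of the furylacetate lithium enolate by the primary iodide forms C2–C3; both C3 epimers are acceptable because C3 is equilibrated at the end.

**Step 12**
Reactants: 15 alkylated furyl ester
Product: 16 bromofuryl aldehyde (C8 aldehyde)
Conditions: (COCl)2, DMSO, CH2Cl2, −78 → −35 °C; Et3N, → rt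
Reagents that add atoms: none
Why: Swern oxidation of a primary triethylsilyl ether goes directly to the aldehyde because activated DMSO cleaves the Si–O bond, which saves a deprotection.

**Step 13**
Reactants: 16 bromofuryl aldehyde
Product: 17 macrocyclic furyl carbinol (ten‑membered carbocycle C1–C10 with the furan across C4–C7; C8 epimers)
Conditions: CrCl2 (8 equiv), NiCl2 (2 mol%), DMSO–THF, 2 mM by slow addition, rt
Reagents that add atoms: none
Why: In this Nozaki–Hiyama–Kishi reaction, Ni(0) inserts into the furyl C–Br bond and the furylchromium formed adds to the aldehyde, closing the ten‑membered ring as a furanophane, a closure with precedent in this ring system.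

**Step 14**
Reactants: 17 macrocyclic furyl carbinol
Product: 18 macrocyclic furyl ketone (C8 ketone)
Conditions: Dess–Martin periodinane, NaHCO3, CH2Cl2, 0 °C → rt
Reagents that add atoms: none
Why: Dess–Martin oxidation converges both C8 epimers to one ketone.

**Step 15**
Reactants: 18 macrocyclic furyl ketone
Product: 19 (8S)‑furyl carbinol
Conditions: RuCl[(S,S)‑TsDPEN](p‑cymene) (2 mol%), HCO2H/Et3N (5:2), CH2Cl2, rt
Reagents that add atoms: none
Why: Noyori asymmetric transfer hydrogenation distinguishes the furyl group from the CH2 group and should set (8S) by reagent control, leaving esters and the alkene alone.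

**Step 16**
Reactants: 19 (8S)‑furyl carbinol
Product: 21 bridged pyranone hemiketal (O8 links C8 and C4; C7 ketone; C5=C6), via Z‑enedione 20 (not isolated)
Conditions: NBS (1.05 equiv), NaHCO3, THF–H2O (4:1), 0 °C
Reagents that add atoms: water O
Why: In the Achmatowicz rearrangement the furan is oxidised and opened to the Z‑enedione, and the C8 hydroxyl closes on the C4 ketone; the strained, electron‑rich furan should react before the trisubstituted alkene.

**Step 17**
Reactants: 21 bridged pyranone hemiketal
Product: 22 bridged pyranone methyl ketal (C4–OMe)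
Conditions: HC(OMe)3, MeOH, PPTS (cat.), 0 °C → rt
Reagents that add atoms: methanol CO; trimethyl orthoformate COC(OC)OC
Why: Acid‑catalysed ketalisation of the hemiketal locks the pyranone so that the ring cannot open under the next, basic step.

**Step 18**
Reactants: 22 bridged pyranone methyl ketal
Product: 25 4,7‑oxa‑bridged hemiketal diol (the target without its urocanate), via methyl ketal carbinol 23 (not isolated), via pyranose hemiketal 24 (not isolated)
Conditions: MeMgBr (1.5 equiv), THF, −78 °C; then 0.5 M HCl, THF–H2O, 0 °C → rt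
Reagents that add atoms: methylmagnesium bromide C[Mg]Br; water O
Why: Grignard 1,2‑addition to the C7 ketone should occur anti to the five‑carbon bridge (C9 to C3) of the bicyclic pyranone, which puts CH3 trans to C9; acid then hydrolyses the ketal and ring–chain tautomerism moves the bridge from O8 to O7, with C4 fixed by the bridge.

**Step 19**
Reactants: 25 4,7‑oxa‑bridged hemiketal diol; 26 (E)‑3‑(1‑methyl‑1H‑imidazol‑4‑yl)acrylic acid
Product: 28 target CNP0113846.1, via pivalic mixed anhydride 27 (not isolated)
Conditions: 26, t‑BuCOCl, Et3N, THF, 0 °C; then 25, DMAP, ClCH2CH2Cl, rt → 60 °C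
Reagents that add atoms: pivaloyl chloride CC(C)(C)C(=O)Cl (in 27 only)
Why: Mixed‑anhydride acylation with DMAP esterifies the only secondary hydroxyl (C8), which locks the 4,7‑oxa‑bridged tautomer, and under the basic conditions C3 should equilibrate through the ring‑opened β‑keto ester to the (3R) epimer.

**Compound list**

1 | pent‑1‑en‑3‑one (ethyl vinyl ketone) | CCC(=O)C=C | starting material
2 | (Z)‑3‑(tert‑butyldimethylsilyloxy)penta‑1,3‑diene | C/C=C(/C=C)O[Si](C)(C)C(C)(C)C | intermediate
3 | 5,6‑dihydro‑2H‑pyran‑2‑one | O=C1C=CCCO1 | starting material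
4 | all‑cis 6‑(tert‑butyldimethylsilyloxy)‑5‑methyl‑3,4,4a,5,8,8a‑hexahydro‑1H‑isochromen‑1‑one; ring‑fusion carbons arranged as in the target | O=C1[C@@H]2CC=C(O[Si](C)(C)C(C)(C)C)[C@H](C)[C@@H]2CCO1 | intermediate
5 | cis‑fused 5‑methyl‑3,4,4a,5‑tetrahydro‑1H‑isochromene‑1,6(8aH)‑dione; methyl cis to the lactone arms | O=C1[C@@H]2C=CC(=O)[C@H](C)[C@@H]2CCO1 | intermediate
6 | trimethylsilyl enol ether of 7 (C12–OTMS, C12=C13) | O=C1[C@@H]2[C@@H](C(C)C)C=C(O[Si](C)(C)C)[C@H](C)[C@@H]2CCO1 | intermediate
7 | cis‑fused 8‑isopropyl‑5‑methylhexahydro‑1H‑isochromene‑1,6‑dione; isopropyl trans to the lactone carbonyl carbon on the neighbouring ring‑fusion carbon; methyl‑bearing carbon as formed (epimerisable, inconsequential) | O=C1[C@@H]2[C@@H](C(C)C)CC(=O)[C@H](C)[C@@H]2CCO1 | intermediate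
8 | enol triflate of 7 toward the methyl‑bearing carbon (C11=C12) | O=C1[C@@H]2[C@@H](C(C)C)CC(OS(=O)(=O)C(F)(F)F)=C(C)[C@@H]2CCO1 | intermediate
9 | cis‑fused 8‑isopropyl‑5‑methyl‑3,4,4a,7,8,8a‑hexahydro‑1H‑isochromen‑1‑one; isopropyl trans to the lactone carbonyl carbon | O=C1[C@@H]2[C@@H](C(C)C)CC=C(C)[C@@H]2CCO1 | intermediate
10 | 2‑[6‑(hydroxymethyl)‑5‑isopropyl‑2‑methylcyclohex‑2‑en‑1‑yl]ethanol; the two arms cis, isopropyl trans to CH2OH | OC[C@@H]1[C@@H](C(C)C)CC=C(C)[C@@H]1CCO | intermediate
11 | triethylsilyl ether of 10 at the hydroxyethyl oxygen | OC[C@@H]1[C@@H](C(C)C)CC=C(C)[C@@H]1CCO[Si](CC)(CC)CC | intermediate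
12 | iodide of 11 (CH2I in place of CH2OH) | IC[C@@H]1[C@@H](C(C)C)CC=C(C)[C@@H]1CCO[Si](CC)(CC)CC | intermediate
13 | methyl 2‑(furan‑2‑yl)acetate | COC(=O)Cc1ccco1 | starting material
14 | methyl 2‑(5‑bromofuran‑2‑yl)acetate | COC(=O)Cc1ccc(Br)o1 | intermediate
15 | methyl 2‑(5‑bromofuran‑2‑yl)‑3‑[6‑isopropyl‑3‑methyl‑2‑(2‑triethylsilyloxyethyl)cyclohex‑3‑en‑1‑yl]propanoate; ring stereocentres as in 10, C3 both epimers | COC(=O)C(c1ccc(Br)o1)C[C@@H]2[C@@H](C(C)C)CC=C(C)[C@@H]2CCO[Si](CC)(CC)CC | intermediate
16 | aldehyde from 15 (2‑oxoethyl arm in place of the silyloxyethyl arm) | COC(=O)C(c1ccc(Br)o1)C[C@@H]2[C@@H](C(C)C)CC=C(C)[C@@H]2CC=O | intermediate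
17 | furanophane carbinol: ten‑membered carbocycle C1–C10 cis‑fused to the cyclohexene, furan oxygen across C4/C7, C8–OH (both epimers), C3–CO2Me (both epimers) | COC(=O)C1C[C@@H]2[C@@H](C(C)C)CC=C(C)[C@@H]2CC(O)c3ccc1o3 | intermediate
18 | furanophane ketone (C8 ketone) | COC(=O)C1C[C@@H]2[C@@H](C(C)C)CC=C(C)[C@@H]2CC(=O)c3ccc1o3 | intermediate
19 | (8S)‑furanophane carbinol | COC(=O)C1C[C@@H]2[C@@H](C(C)C)CC=C(C)[C@@H]2C[C@H](O)c3ccc1o3 | intermediate
20 | ring‑opened (5Z)‑4,7‑diketo‑8‑hydroxy ten‑membered carbocycle | COC(=O)C1C[C@@H]2[C@@H](C(C)C)CC=C(C)[C@@H]2C[C@H](O)C(=O)/C=C\C1=O | intermediate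
21 | bridged pyranone hemiketal: O8 links C8 and C4, C4–OH, C7 ketone, C5=C6; C3 and C9 cis on the pyranone | COC(=O)C1C[C@@H]2[C@@H](C(C)C)CC=C(C)[C@@H]2C[C@@H]3O[C@@]1(O)C=CC3=O | intermediate
22 | methyl ketal of 21 (C4–OMe) | COC(=O)C1C[C@@H]2[C@@H](C(C)C)CC=C(C)[C@@H]2C[C@@H]3O[C@@]1(OC)C=CC3=O | intermediate
23 | C7 tertiary carbinol of 22 (C7–CH3 trans to C9, C7–OH cis to C9) | COC(=O)C1C[C@@H]2[C@@H](C(C)C)CC=C(C)[C@@H]2C[C@@H]3O[C@@]1(OC)C=C[C@]3(C)O | intermediate
24 | pyranose hemiketal from 23 (C4–OH) | COC(=O)C1C[C@@H]2[C@@H](C(C)C)CC=C(C)[C@@H]2C[C@@H]3O[C@@]1(O)C=C[C@]3(C)O | intermediate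
25 | 4,7‑oxa‑bridged hemiketal diol (target with free C8–OH; C3 drawn as the equilibrated 3R epimer) | COC(=O)[C@@H]1C[C@@H]2[C@@H](C(C)C)CC=C(C)[C@@H]2C[C@H](O)[C@]2(C)C=C[C@@]1(O)O2 | intermediate
26 | (E)‑3‑(1‑methyl‑1H‑imidazol‑4‑yl)acrylic acid (N‑methylurocanic acid) | OC(=O)/C=C/c1cn(C)cn1 | starting material
27 | mixed anhydride of 26 with pivalic acid | CC(C)(C)C(=O)OC(=O)/C=C/c1cn(C)cn1 | intermediate
28 | CNP0113846.1: (1R,3R,4R,7S,8S,10R,14R) in eunicellane numbering; 8‑O‑(E)‑N‑methylurocanoyl, 4‑hydroxy‑4,7‑oxa‑bridged, methyl ester on C3 | COC(=O)[C@@H]1C[C@@H]2[C@@H](C(C)C)CC=C(C)[C@@H]2C[C@H](OC(=O)/C=C/c2cn(C)cn2)[C@]2(C)C=C[C@@]1(O)O2 | target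

**Totals**

Total step count: 19. Longest linear sequence: 18 (steps 1–9 and 11–19).

**Steps most likely to fail**

1. Step 2. The δ‑lactone is a weak dienophile at the edge of the catalyst's scope. The diene may be consumed by Lewis‑acid desilylation or by a Mukaiyama–Michael addition that does not close the ring, and enantiofacial discrimination may be poor or of the opposite sense. The fallback sets out from 2 and 3 and returns at 5. An achiral promoter (Et2AlCl, CH2Cl2, −78 °C) or heat (toluene, sealed tube) gives the racemic cycloadduct, that is 4 together with its enantiomer ent‑4 F1. Saegusa oxidation as in step 3 gives 5 together with its enantiomer ent‑5 F2. Preparative chiral‑phase SFC then separates 5 from F2.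

2. Step 13. Strain in the furanophane may divert the organochromium species to protodebromination or to intermolecular coupling. The fallback sets out from 12 and 13 and returns at 18. Alkylation of the lithium enolate of 13 with 12 (as in step 11) gives the bromine‑free ester F3. HF·pyridine gives the primary alcohol F4, and TEMPO/PhI(OAc)2 in MeCN–H2O gives the carboxylic acid F5. Trifluoroacetic anhydride in CH2Cl2 at high dilution gives the mixed trifluoroacetic anhydride F6, which acylates the free furan α‑position (intramolecular Friedel–Crafts acylation) to give ketone 18 directly.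

3. Step 18. Facial selectivity at C7 may erode if the pyranone ring opens or chelates under the Grignard conditions. Competing attack on the esters and acid‑promoted dehydration of the hemiketal during hydrolysis are further risks. The fallback sets out from 19 and returns at 25. TBSOTf/2,6‑lutidine gives the C8 silyl ether F7. NBS/NaHCO3 in acetone–water, then pyridine, opens the furan to the Z‑enedione F8, which cannot form a pyranone. MeMgBr (2.2 equiv; the first equivalent enolises the β‑keto ester and masks C4) adds to the C7 ketone under Felkin–Anh control, anti to the non‑chelating silyloxy group. The C7 alkoxide then closes on C4 to give the silylated bridged hemiketal F9, and HF·pyridine gives 25.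

**Further compounds**

F1 | step 2 | ent‑4 (enantiomer of the cycloadduct) | O=C1[C@H]2CC=C(O[Si](C)(C)C(C)(C)C)[C@@H](C)[C@H]2CCO1
F2 | step 2 | ent‑5 (enantiomer of the enone lactone) | O=C1[C@H]2C=CC(=O)[C@@H](C)[C@H]2CCO1
F3 | step 13 | methyl 2‑(furan‑2‑yl)‑3‑[6‑isopropyl‑3‑methyl‑2‑(2‑triethylsilyloxyethyl)cyclohex‑3‑en‑1‑yl]propanoate | COC(=O)C(c1ccco1)C[C@@H]2[C@@H](C(C)C)CC=C(C)[C@@H]2CCO[Si](CC)(CC)CC
F4 | step 13 | primary alcohol from F3 | COC(=O)C(c1ccco1)C[C@@H]2[C@@H](C(C)C)CC=C(C)[C@@H]2CCO
F5 | step 13 | carboxylic acid from F4 | COC(=O)C(c1ccco1)C[C@@H]2[C@@H](C(C)C)CC=C(C)[C@@H]2CC(=O)O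
F6 | step 13 | mixed trifluoroacetic anhydride of F5 | COC(=O)C(c1ccco1)C[C@@H]2[C@@H](C(C)C)CC=C(C)[C@@H]2CC(=O)OC(=O)C(F)(F)F
F7 | step 18 | tert‑butyldimethylsilyl ether of 19 | COC(=O)C1C[C@@H]2[C@@H](C(C)C)CC=C(C)[C@@H]2C[C@H](O[Si](C)(C)C(C)(C)C)c3ccc1o3
F8 | step 18 | (5Z)‑4,7‑diketone with C8–OTBS | COC(=O)C1C[C@@H]2[C@@H](C(C)C)CC=C(C)[C@@H]2C[C@H](O[Si](C)(C)C(C)(C)C)C(=O)/C=C\C1=O
F9 | step 18 | C8‑O‑TBS ether of 25 | COC(=O)[C@@H]1C[C@@H]2[C@@H](C(C)C)CC=C(C)[C@@H]2C[C@H](O[Si](C)(C)C(C)(C)C)[C@]2(C)C=C[C@@]1(O)O2
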